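The route rests on disconnecting the C2–C3 bond of the pyranone ring C. The precursor is an open diazomethyl ketone: ring A already carries the methoxy, geranyl and silyloxy groups, its acyl carbon (C4) bears the diazo carbon (C3), and the ortho oxygen (O1) bears a 4-silyloxybenzyl group whose CH2 becomes C2. A chiral dirhodium carboxylate turns C3 into a carbene that inserts into one enantiotopic C2–H bond, closing ring C and setting C2 in one operation. The step exploits the C2–H bonds, doubly activated by O1 and by the para-oxygenated ring B and placed 1,6 to C3. The C3 hydroxyl then enters trans to the aryl group by enolate oxidation.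

Key step: step 6

Remark: the enantiomer of Rh2(PTTL)4 (dirhodium tetrakis[N-phthaloyl-tert-leucinate]) in step 6 is chosen by screening to give the 2S flavanone.

Abbreviations: TBS = tert-butyldimethylsilyl; geranyl = (2E)-3,7-dimethylocta-2,6-dien-1-yl; flavonoid numbering (O1, C2, C3, C4, C4a, C5–C8, C8a; rings A, B, C) is used for the chromanone core and its precursors.

Step 1
Reactants: 1 1-(2,4,6-trihydroxyphenyl)ethan-1-one (phloroacetophenone); 2 geranyl bromide
Product: 3 1-(3-geranyl-2,4,6-trihydroxyphenyl)ethan-1-one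
Conditions: 10% aq KOH, 0 °C → rt
Reagents that add atoms: none
Why: C-alkylation of the ambident phloroacetophenone anion by SN2 displacement on the primary allylic bromide (in water the solvated phenoxide oxygens are shielded, so carbon reacts), and because the two free ring carbons are equivalent a single mono-C-geranyl isomer with the E double bond untouched should result.

Step 2
Reactants: 3 1-(3-geranyl-2,4,6-trihydroxyphenyl)ethan-1-one
Product: 4 1-{4-[(TBS)oxy]-3-geranyl-2,6-dihydroxyphenyl}ethan-1-one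
Conditions: TBSCl (1.05 equiv), imidazole, CH2Cl2, 0 °C
Reagents that add atoms: tert-butyldimethylsilyl chloride, CC(C)(C)[Si](C)(C)Cl
Why: Selective O-silylation, since the 4-hydroxyl para to the acetyl group is the most acidic one and the only one that never hydrogen-bonds to the ketone, so one equivalent of silyl chloride should go there.

Step 3
Reactants: 4 1-{4-[(TBS)oxy]-3-geranyl-2,6-dihydroxyphenyl}ethan-1-one; 5 {4-[(TBS)oxy]phenyl}methanol
Product: 6 1-[6-({4-[(TBS)oxy]phenyl}methoxy)-4-[(TBS)oxy]-3-geranyl-2-hydroxyphenyl]ethan-1-one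
Conditions: PPh3, DIAD, THF, 0 °C → rt
Reagents that add atoms: none
Why: Mitsunobu etherification, in which the ortho hydroxyl flanked only by a ring hydrogen should react in preference to the one wedged between the acetyl and geranyl groups, after which the last hydroxyl is tied up in the hydrogen bond to the ketone and the reaction should stop at the mono-ether; this fixes the future O1 para to the geranyl group.

Step 4
Reactants: 6 1-[6-({4-[(TBS)oxy]phenyl}methoxy)-4-[(TBS)oxy]-3-geranyl-2-hydroxyphenyl]ethan-1-one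
Product: 7 1-[6-({4-[(TBS)oxy]phenyl}methoxy)-4-[(TBS)oxy]-3-geranyl-2-methoxyphenyl]ethan-1-one
Conditions: MeOH, PPh3, DIAD, THF, 0 → 40 °C
Reagents that add atoms: methanol, CO
Why: Mitsunobu methylation of the remaining chelated phenol under neutral conditions that spare both aryl silyl ethers, methanol being the least hindered alcohol partner for this crowded position.

Step 5
Reactants: 7 1-[6-({4-[(TBS)oxy]phenyl}methoxy)-4-[(TBS)oxy]-3-geranyl-2-methoxyphenyl]ethan-1-one
Product: 9 2-diazo-1-[6-({4-[(TBS)oxy]phenyl}methoxy)-4-[(TBS)oxy]-3-geranyl-2-methoxyphenyl]ethan-1-one, via trifluoroacetyl ketone 8 (not isolated)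
Conditions: LiN(SiMe3)2, THF, −78 °C; CF3CO2CH2CF3; then MsN3, Et3N, H2O (1 equiv), MeCN, rt
Reagents that add atoms: methanesulfonyl azide, CS(=O)(=O)N=[N+]=[N-]
Why: Detrifluoroacetylative diazo transfer, in which the lithium enolate of the methyl ketone is trifluoroacetylated to the activated 1,3-diketone 8, which takes the diazo group from the sulfonyl azide and loses the trifluoroacetyl group as the sulfonamide, a sequence suited to aryl methyl ketones that resist direct diazo transfer.

Step 6
Reactants: 9 2-diazo-1-[6-({4-[(TBS)oxy]phenyl}methoxy)-4-[(TBS)oxy]-3-geranyl-2-methoxyphenyl]ethan-1-one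
Product: 10 (2S)-7-[(TBS)oxy]-2-{4-[(TBS)oxy]phenyl}-6-geranyl-5-methoxy-2,3-dihydro-4H-chromen-4-one
Conditions: Rh2(PTTL)4 (2 mol %, enantiomer giving the 2S product), toluene, 0 °C, slow addition of 9
Reagents that add atoms: none
Why: The dirhodium carboxylate extrudes N2 from 9 to give an electrophilic, rhodium-bound acyl carbene at C3, which inserts through a concerted, hydride-transfer-like three-centre transition state into a C–H bond of the O1–CH2–aryl methylene and so forms the C2–C3 bond. The closest known reaction type is the dirhodium-carboxylate-catalysed intramolecular C–H insertion of 2-alkoxyphenyl α-diazo ketones to chroman-4-ones, including its enantioselective form with chiral carboxylate ligands. Ring C closes by a 1,6-insertion through a six-membered transition state (C3, C4, C4a, C8a, O1, C2), the 1,5-position being the oxygen itself and therefore unavailable. The single new stereocenter, C2, is set by the catalyst, whose chiral carboxylate pocket distinguishes the two enantiotopic benzylic hydrogens; the 2S flavanone is the one whose spatial arrangement matches C2 of the target. The step needs selectivity for this C–H bond over the methoxy C–H bonds, over oxonium-ylide formation at O1 followed by 1,2-benzyl shift, and over cyclopropanation of the geranyl alkenes: the chosen C–H bond is the only one activated both by an adjacent oxygen and by a para-silyloxyphenyl group, O1 is a weakly basic aryl ether oxygen conjugated to the acyl arene, the geranyl alkenes cannot reach C3 through a small ring, and slow addition should suppress bimolecular pathways.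

Step 7
Reactants: 10 (2S)-7-[(TBS)oxy]-2-{4-[(TBS)oxy]phenyl}-6-geranyl-5-methoxy-2,3-dihydro-4H-chromen-4-one
Product: 12 (2R,3R)-7-[(TBS)oxy]-2-{4-[(TBS)oxy]phenyl}-6-geranyl-3-hydroxy-5-methoxy-2,3-dihydro-4H-chromen-4-one, via potassium enolate 11 (not isolated)
Conditions: KN(SiMe3)2, THF, −78 °C; 2-(phenylsulfonyl)-3-phenyloxaziridine, −78 °C; AcOH, −78 °C
Reagents that add atoms: 2-(phenylsulfonyl)-3-phenyloxaziridine, O=S(=O)(c1ccccc1)N1OC1c1ccccc1
Why: Enolate hydroxylation with an N-sulfonyloxaziridine (electrophilic oxygen transfer to the potassium enolate 11), the reagent approaching C3 from the face opposite the C2 aryl group so that the new C3 stereocenter is set trans (3R) under substrate control, while the isolated trisubstituted alkenes of the geranyl chain should not react with this oxidant at −78 °C.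

Step 8
Reactants: 12 (2R,3R)-7-[(TBS)oxy]-2-{4-[(TBS)oxy]phenyl}-6-geranyl-3-hydroxy-5-methoxy-2,3-dihydro-4H-chromen-4-one
Product: 13 (2R,3R)-6-geranyl-3,7-dihydroxy-2-(4-hydroxyphenyl)-5-methoxy-2,3-dihydro-4H-chromen-4-one (CNP0177937.1)
Conditions: HF·pyridine, pyridine, THF, 0 °C → rt
Reagents that add atoms: none
Why: Fluoride-mediated cleavage of both aryl silyl ethers under buffered, non-basic conditions, which should leave the base-sensitive trans-dihydroflavonol stereocenters and the acid-sensitive geranyl chain untouched.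

Compound list
1 | 1-(2,4,6-trihydroxyphenyl)ethan-1-one (phloroacetophenone) | CC(=O)c1c(O)cc(O)cc1O | starting material
2 | geranyl bromide, (2E)-1-bromo-3,7-dimethylocta-2,6-diene | BrC/C=C(\C)CCC=C(C)C | starting material
3 | 1-(3-geranyl-2,4,6-trihydroxyphenyl)ethan-1-one | CC(=O)c1c(O)cc(O)c(C/C=C(\C)CCC=C(C)C)c1O | intermediate
4 | 1-{4-[(TBS)oxy]-3-geranyl-2,6-dihydroxyphenyl}ethan-1-one | CC(=O)c1c(O)cc(O[Si](C)(C)C(C)(C)C)c(C/C=C(\C)CCC=C(C)C)c1O | intermediate
5 | {4-[(TBS)oxy]phenyl}methanol | OCc1ccc(O[Si](C)(C)C(C)(C)C)cc1 | starting material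
6 | 1-[6-({4-[(TBS)oxy]phenyl}methoxy)-4-[(TBS)oxy]-3-geranyl-2-hydroxyphenyl]ethan-1-one | CC(=O)c1c(OCc2ccc(O[Si](C)(C)C(C)(C)C)cc2)cc(O[Si](C)(C)C(C)(C)C)c(C/C=C(\C)CCC=C(C)C)c1O | intermediate
7 | 1-[6-({4-[(TBS)oxy]phenyl}methoxy)-4-[(TBS)oxy]-3-geranyl-2-methoxyphenyl]ethan-1-one | CC(=O)c1c(OCc2ccc(O[Si](C)(C)C(C)(C)C)cc2)cc(O[Si](C)(C)C(C)(C)C)c(C/C=C(\C)CCC=C(C)C)c1OC | intermediate
8 | 4,4,4-trifluoro-1-[6-({4-[(TBS)oxy]phenyl}methoxy)-4-[(TBS)oxy]-3-geranyl-2-methoxyphenyl]butane-1,3-dione (formed as its lithium enolate) | O=C(CC(=O)C(F)(F)F)c1c(OCc2ccc(O[Si](C)(C)C(C)(C)C)cc2)cc(O[Si](C)(C)C(C)(C)C)c(C/C=C(\C)CCC=C(C)C)c1OC | intermediate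
9 | 2-diazo-1-[6-({4-[(TBS)oxy]phenyl}methoxy)-4-[(TBS)oxy]-3-geranyl-2-methoxyphenyl]ethan-1-one | [N-]=[N+]=CC(=O)c1c(OCc2ccc(O[Si](C)(C)C(C)(C)C)cc2)cc(O[Si](C)(C)C(C)(C)C)c(C/C=C(\C)CCC=C(C)C)c1OC | intermediate
10 | (2S)-7-[(TBS)oxy]-2-{4-[(TBS)oxy]phenyl}-6-geranyl-5-methoxy-2,3-dihydro-4H-chromen-4-one | COc1c(C/C=C(\C)CCC=C(C)C)c(O[Si](C)(C)C(C)(C)C)cc2c1C(=O)C[C@@H](c1ccc(O[Si](C)(C)C(C)(C)C)cc1)O2 | intermediate
11 | potassium enolate of 10 (C3=C4 enolate, 2S) | COc1c(C/C=C(\C)CCC=C(C)C)c(O[Si](C)(C)C(C)(C)C)cc2c1C([O-])=C[C@@H](c1ccc(O[Si](C)(C)C(C)(C)C)cc1)O2.[K+] | intermediate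
12 | (2R,3R)-7-[(TBS)oxy]-2-{4-[(TBS)oxy]phenyl}-6-geranyl-3-hydroxy-5-methoxy-2,3-dihydro-4H-chromen-4-one | COc1c(C/C=C(\C)CCC=C(C)C)c(O[Si](C)(C)C(C)(C)C)cc2c1C(=O)[C@H](O)[C@@H](c1ccc(O[Si](C)(C)C(C)(C)C)cc1)O2 | intermediate
13 | (2R,3R)-6-geranyl-3,7-dihydroxy-2-(4-hydroxyphenyl)-5-methoxy-2,3-dihydro-4H-chromen-4-one | COc1c(C/C=C(\C)CCC=C(C)C)c(O)cc2c1C(=O)[C@H](O)[C@@H](c1ccc(O)cc1)O2 | target

Total step count: 8. Longest linear sequence: 8 steps (1 → 13).

Steps most likely to fail

Step 6 (key step). What may go wrong: capture of the carbene by O1 to give an oxonium ylide that undergoes 1,2-benzyl shift instead of C–H insertion, or poor discrimination of the two enantiotopic hydrogens. The fallback sets out from 7 and comes back at 10; it closes the same C2–C3 bond through a cation instead of a carbene. Ketone 7 would be converted with KN(SiMe3)2 and Ac2O (THF, −78 °C) into the enol acetate F1. DDQ (2,6-dichloropyridine, LiClO4, 1,2-dichloroethane) should abstract hydride from the 4-silyloxybenzylic CH2, the most easily oxidised C–H bond, and the resulting aryl oxocarbenium ion should be captured at carbon by the enol acetate in a 6-endo closure to give the racemic flavanone F2. Kinetic resolution of F2 by asymmetric transfer hydrogenation (Cp*RhCl[(R,R)-TsDPEN] or its antipode, whichever consumes the 2R ketone, HCO2H/Et3N) should reduce the unwanted enantiomer to the cis-flavan-4-ol F3 and leave 10.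

Step 7. What may go wrong: β-elimination of the enolate with opening of ring C, which erases the C2 configuration, or poor facial selectivity of the oxygen transfer. The fallback sets out from 10 and comes back at 12; it avoids a free enolate. Soft enolisation of 10 with Me3SiOTf/Et3N (CH2Cl2, 0 °C) should give the silyl enol ether F4. Lewis-acid-catalysed O-selective nitroso aldol reaction of F4 with nitrosobenzene (Et3SiOTf cat., CH2Cl2, −78 °C) should give the α-anilinooxy ketone F5, again by attack anti to the C2 aryl group. CuSO4 in MeOH (0 °C) should then cleave the N–O bond to 12.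

Step 3. What may go wrong: etherification at the wrong ortho hydroxyl (the one beside the geranyl chain) or at both. The fallback sets out from 1 and comes back at 6; it inverts the order of events so that the ring-C oxygen is chosen on a symmetrical substrate. Phloroacetophenone 1 would be silylated at the 4-hydroxyl (TBSCl, imidazole, CH2Cl2) to the silyl ether F6. Mitsunobu reaction of F6 with 5 (PPh3, DIAD, THF) on either of the two equivalent ortho hydroxyls should give the mono-ether F7. Ortho C-alkylation of the sodium phenoxide of F7 with 2 (NaH, toluene, rt) should place the geranyl group beside the remaining chelated hydroxyl, the para position being screened by its two flanking ethers, and so give 6.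

Further compounds
F1 | step 6 | 1-[6-({4-[(TBS)oxy]phenyl}methoxy)-4-[(TBS)oxy]-3-geranyl-2-methoxyphenyl]ethenyl acetate | CC(=O)OC(=C)c1c(OCc2ccc(O[Si](C)(C)C(C)(C)C)cc2)cc(O[Si](C)(C)C(C)(C)C)c(C/C=C(\C)CCC=C(C)C)c1OC
F2 | step 6 | racemic 7-[(TBS)oxy]-2-{4-[(TBS)oxy]phenyl}-6-geranyl-5-methoxy-2,3-dihydro-4H-chromen-4-one | COc1c(C/C=C(\C)CCC=C(C)C)c(O[Si](C)(C)C(C)(C)C)cc2c1C(=O)CC(c1ccc(O[Si](C)(C)C(C)(C)C)cc1)O2
F3 | step 6 | (2R,4R)-7-[(TBS)oxy]-2-{4-[(TBS)oxy]phenyl}-6-geranyl-5-methoxy-3,4-dihydro-2H-chromen-4-ol | COc1c(C/C=C(\C)CCC=C(C)C)c(O[Si](C)(C)C(C)(C)C)cc2c1[C@H](O)C[C@H](c1ccc(O[Si](C)(C)C(C)(C)C)cc1)O2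
F4 | step 7 | (2S)-7-[(TBS)oxy]-2-{4-[(TBS)oxy]phenyl}-6-geranyl-5-methoxy-4-[(trimethylsilyl)oxy]-2H-chromene | COc1c(C/C=C(\C)CCC=C(C)C)c(O[Si](C)(C)C(C)(C)C)cc2c1C(O[Si](C)(C)C)=C[C@@H](c1ccc(O[Si](C)(C)C(C)(C)C)cc1)O2
F5 | step 7 | (2R,3R)-3-(anilinooxy)-7-[(TBS)oxy]-2-{4-[(TBS)oxy]phenyl}-6-geranyl-5-methoxy-2,3-dihydro-4H-chromen-4-one | COc1c(C/C=C(\C)CCC=C(C)C)c(O[Si](C)(C)C(C)(C)C)cc2c1C(=O)[C@H](ONc1ccccc1)[C@@H](c1ccc(O[Si](C)(C)C(C)(C)C)cc1)O2
F6 | step 3 | 1-{4-[(TBS)oxy]-2,6-dihydroxyphenyl}ethan-1-one | CC(=O)c1c(O)cc(O[Si](C)(C)C(C)(C)C)cc1O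
F7 | step 3 | 1-[2-({4-[(TBS)oxy]phenyl}methoxy)-4-[(TBS)oxy]-6-hydroxyphenyl]ethan-1-one | CC(=O)c1c(O)cc(O[Si](C)(C)C(C)(C)C)cc1OCc1ccc(O[Si](C)(C)C(C)(C)C)cc1
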